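**Retrosynthetic overview**

- The plan rests on ring A. The C5 methoxy oxygen sits peri to the C4 carbonyl of ring C, and the other two ring A oxygens (C7, C8) are the 4- and 3-oxygens of 2,3,4-trihydroxyacetophenone. The C5–O bond is therefore cut last.
- Target 9 ⇒ (O–CH3) 5-hydroxyflavone 8 ⇒ (C5–O, carbonyl-directed C–H oxygenation) 2',3',4',7,8-pentamethoxyflavone 6.
- 6 ⇒ (O1–C2 closure and dehydrogenation) 2'-hydroxychalcone 4 ⇒ (Cα=Cβ, Claisen–Schmidt) acetophenone 2 + aldehyde 3; 2 ⇒ trihydroxyacetophenone 1.
- Ring order: rings A and B are bought as benzenoid starting materials; ring C (the pyranone) is the only ring built, in step 3; no ring closes after that.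

Key step: step 4

**Route**

Step 1
Reactants: 1 2,3,4-trihydroxyacetophenone
Product: 2 2'-hydroxy-3',4'-dimethoxyacetophenone
Conditions: Me2SO4 (2.1 equiv), K2CO3, acetone, reflux, N2
Reagents that add atoms: dimethyl sulfate, COS(=O)(=O)OC
Why: Williamson O-methylation under weak base, in which the 2-OH is held in a six-membered hydrogen bond to the acetyl oxygen and is much the least nucleophilic, so two equivalents of Me2SO4 should stop at the 3,4-dimethyl ether.

Step 2
Reactants: 2 2'-hydroxy-3',4'-dimethoxyacetophenone; 3 2,3,4-trimethoxybenzaldehyde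
Product: 4 (E)-1-(2-hydroxy-3,4-dimethoxyphenyl)-3-(2,3,4-trimethoxyphenyl)prop-2-en-1-one
Conditions: KOH (50% aq), EtOH, rt; then dilute HCl
Reagents that add atoms: none
Why: Claisen–Schmidt (crossed aldol) condensation, in which the aldehyde has no α-hydrogen, the acetophenone enolate adds to it, and E1cB loss of water gives the conjugated enone as its thermodynamic (E) isomer.

Step 3
Reactants: 4 (E)-1-(2-hydroxy-3,4-dimethoxyphenyl)-3-(2,3,4-trimethoxyphenyl)prop-2-en-1-one
Product: 6 2',3',4',7,8-pentamethoxyflavone, via racemic flavanone 5 (not isolated)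
Conditions: I2 (10 mol%), DMSO, 130 °C
Reagents that add atoms: none
Why: Iodine-catalysed oxidative cyclisation of a 2'-hydroxychalcone, in which 6-endo-trig oxa-Michael closure gives flavanone 5, I2 dehydrogenates it through its enol while DMSO reoxidises HI to I2, and the transient C2 stereocentre of 5 vanishes when ring C becomes the pyranone.

Step 4
Reactants: 6 2',3',4',7,8-pentamethoxyflavone
Product: 8 5-hydroxy-2',3',4',7,8-pentamethoxyflavone, via 5-trifluoroacetoxy flavone 7 (not isolated)
Conditions: [RuCl2(p-cymene)]2 (5 mol%), PhI(OCOCF3)2 (2 equiv), CF3CO2H/(CF3CO)2O, 80 °C; then aq. Na2S2O3, then aq. NaHCO3/MeOH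
Reagents that add atoms: [bis(trifluoroacetoxy)iodo]benzene, PhI(OCOCF3)2, O=C(OI(OC(=O)C(F)(F)F)c1ccccc1)C(F)(F)F (one trifluoroacetate oxygen becomes the C5 oxygen; the ligand exchanges with the CF3CO2H medium, OC(=O)C(F)(F)F)
Why: Chloride–trifluoroacetate exchange should give an electrophilic divalent ruthenium carboxylate that binds the C4 carbonyl oxygen and breaks the peri C5–H bond by carboxylate-assisted deprotonation, giving a five-membered ruthenacycle (Ru, C5, C4a, C4, O); PhI(OCOCF3)2 oxidises this to tetravalent ruthenium, and C–O reductive elimination releases aryl trifluoroacetate 7 and divalent ruthenium. The closest known reaction type is the ketone-directed ruthenium-catalysed ortho C–H hydroxylation of aryl ketones with a trivalent iodine oxidant in CF3CO2H/(CF3CO)2O, which has been applied to C5 of chromones and flavones. No ring closes and no stereocentre forms. The step needs C5 over C6 (the site favoured by undirected electrophiles, ortho to the 7-methoxy group), over C3 and over the two free positions of ring B; only C5–H can reach a metal held on the C4 oxygen in a five-membered chelate, and C5 is also para to the 8-methoxy group, which helps metalation. It also needs the oxidant to spare the methoxyarenes: the acid protonates the pyranone and so deactivates both aryl rings, and the product stays masked as ester 7 until the oxidant is quenched, which prevents oxidation of the free para-methoxyphenol to the 5,8-quinone. Mild aqueous base then cleaves the trifluoroacetate at its acyl carbon to phenol 8.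

Step 5
Reactants: 8 5-hydroxy-2',3',4',7,8-pentamethoxyflavone
Product: 9 2',3',4',5,7,8-hexamethoxyflavone
Conditions: Me2SO4 (excess), K2CO3, acetone, reflux
Reagents that add atoms: dimethyl sulfate, COS(=O)(=O)OC
Why: Williamson O-methylation, in which the 5-OH is hydrogen-bonded to the C4 carbonyl and reacts slowly but is the only nucleophilic site left, so excess Me2SO4 at reflux should take it to completion.

**Compound list**

1 | 2,3,4-trihydroxyacetophenone | CC(=O)c1ccc(O)c(O)c1O | starting material
2 | 2'-hydroxy-3',4'-dimethoxyacetophenone | CC(=O)c1ccc(OC)c(OC)c1O | intermediate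
3 | 2,3,4-trimethoxybenzaldehyde | COc1ccc(C=O)c(OC)c1OC | starting material
4 | (E)-1-(2-hydroxy-3,4-dimethoxyphenyl)-3-(2,3,4-trimethoxyphenyl)prop-2-en-1-one | COc1ccc(/C=C/C(=O)c2ccc(OC)c(OC)c2O)c(OC)c1OC | intermediate
5 | 7,8-dimethoxy-2-(2,3,4-trimethoxyphenyl)chroman-4-one (racemic, formed in the flask) | COc1ccc(C2CC(=O)c3ccc(OC)c(OC)c3O2)c(OC)c1OC | intermediate
6 | 2',3',4',7,8-pentamethoxyflavone | COc1ccc(-c2cc(=O)c3ccc(OC)c(OC)c3o2)c(OC)c1OC | intermediate
7 | 2',3',4',7,8-pentamethoxyflavon-5-yl trifluoroacetate (formed in the flask) | COc1ccc(-c2cc(=O)c3c(OC(=O)C(F)(F)F)cc(OC)c(OC)c3o2)c(OC)c1OC | intermediate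
8 | 5-hydroxy-2',3',4',7,8-pentamethoxyflavone | COc1ccc(-c2cc(=O)c3c(O)cc(OC)c(OC)c3o2)c(OC)c1OC | intermediate
9 | 2',3',4',5,7,8-hexamethoxyflavone | COc1ccc(-c2cc(=O)c3c(OC)cc(OC)c(OC)c3o2)c(OC)c1OC | target

**Step count**

Total steps: 5. Longest linear sequence: 5 steps (1 → 2 → 4 → 6 → 8 → 9); aldehyde 3 enters in step 2.

**Steps most likely to fail**

Step 4. The trivalent iodine oxidant may attack the methoxyarenes without direction by the metal (radical-cation chemistry on ring B, trifluoroacetoxylation at C6). Catalyst turnover may also stall because the protonated carbonyl binds ruthenium poorly. K2S2O8 as oxidant would be tried first. The fallback brings the C5 oxygen in from the start; it sets out from aldehyde 3 and returns to the route at target 9.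
- Purchased 1,2,3,5-tetramethoxybenzene (COc1cc(OC)c(OC)c(OC)c1) would be acetylated with AcCl and AlCl3 in Et2O to 2',3',4',6'-tetramethoxyacetophenone F1.
- Excess AlCl3 should demethylate F1 in the same flask at the ortho methoxy group that is flanked by a second methoxy group, through the aluminium chelate of the ketone, giving 2'-hydroxy-3',4',6'-trimethoxyacetophenone F2.
- Claisen–Schmidt condensation of F2 with 3 (KOH, EtOH) would give (E)-1-(2-hydroxy-3,4,6-trimethoxyphenyl)-3-(2,3,4-trimethoxyphenyl)prop-2-en-1-one F3.
- Cyclisation of F3 with I2 in DMSO would give 9 directly.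

Step 3. Electrophilic iodination of ring A, arrest at the flavanone stage, or cleavage of a methyl ether by HI at high temperature may erode the oxidative cyclisation. The fallback is a Baker–Venkataraman sequence; it sets out from acetophenone 2 and returns at flavone 6.
- Purchased 2,3,4-trimethoxybenzoic acid (COc1ccc(C(=O)O)c(OC)c1OC) would be converted with (COCl)2 and catalytic DMF into 2,3,4-trimethoxybenzoyl chloride F4.
- Acylation of 2 with F4 in pyridine would give 6-acetyl-2,3-dimethoxyphenyl 2,3,4-trimethoxybenzoate F5.
- KOH in pyridine would bring about the acyl shift from oxygen to carbon, giving 1-(2-hydroxy-3,4-dimethoxyphenyl)-3-(2,3,4-trimethoxyphenyl)propane-1,3-dione F6.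
- Cyclodehydration of F6 with catalytic H2SO4 in AcOH would give 6.

Step 1. Site discrimination may be lost, either by alkylation reaching the chelated 2-OH or by incomplete alkylation that leaves mixtures of mono-ethers. The fallback reverses the logic; it sets out from 1 and returns at 2.
- Exhaustive methylation of 1 (excess Me2SO4, K2CO3, acetone, reflux) would give 2',3',4'-trimethoxyacetophenone F7.
- One equivalent of BCl3 in CH2Cl2 at low temperature should then cleave only the methoxy group ortho to the carbonyl, through the boron chelate of the ketone, to give 2.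

**Further compounds**

F1 | step 4 | 2',3',4',6'-tetramethoxyacetophenone | CC(=O)c1c(OC)cc(OC)c(OC)c1OC
F2 | step 4 | 2'-hydroxy-3',4',6'-trimethoxyacetophenone | CC(=O)c1c(OC)cc(OC)c(OC)c1O
F3 | step 4 | (E)-1-(2-hydroxy-3,4,6-trimethoxyphenyl)-3-(2,3,4-trimethoxyphenyl)prop-2-en-1-one | COc1ccc(/C=C/C(=O)c2c(OC)cc(OC)c(OC)c2O)c(OC)c1OC
F4 | step 3 | 2,3,4-trimethoxybenzoyl chloride | COc1ccc(C(=O)Cl)c(OC)c1OC
F5 | step 3 | 6-acetyl-2,3-dimethoxyphenyl 2,3,4-trimethoxybenzoate | COc1ccc(C(=O)Oc2c(C(C)=O)ccc(OC)c2OC)c(OC)c1OC
F6 | step 3 | 1-(2-hydroxy-3,4-dimethoxyphenyl)-3-(2,3,4-trimethoxyphenyl)propane-1,3-dione | COc1ccc(C(=O)CC(=O)c2ccc(OC)c(OC)c2O)c(OC)c1OC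
F7 | step 1 | 2',3',4'-trimethoxyacetophenone | CC(=O)c1ccc(OC)c(OC)c1OC
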